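**Retrosynthetic overview**

1. The two esters go on last. The C8 carbinol comes from 1,2-reduction of a C6=C7 enone (this step also resolves the racemate), the enone from dehydrogenation of a C8 ketone, and the C4 carbinol from a hydroxyl-directed reduction of a C4 ketone.
2. The seven-membered ring B comes from glycol cleavage of a cyclobutane-1,2-diol. The enabling feature is that the two oxygen-bearing carbons C4 and C8 of ring B are 1,4-related through the ring-fusion bond C3a–C8a, so a temporary C4–C8 bond turns C4, C8, C8a and C3a into a four-membered ring fused to ring A and to a temporary cyclopentane (C4–C5–C6–C7–C8).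
3. That cyclobutane comes from an enone–alkene [2+2] photocycloaddition of 2-methoxy-3-methylcyclopent-2-enone (ring A with the C8a methyl group) with 4-methyl-1,2-bis(trimethylsilyloxy)cyclopentene; it forms C8–C8a and C3a–C4 in one operation.
4. The C3a methoxy group is a temporary leaving group: after ring expansion SmI2 gives the C3a=C4 enolate, and kinetic protonation sets the trans ring fusion. C3 is set earlier by convex-face addition of isopropyl to the photoadduct.
5. Ring order: ring A (five-membered, bought), then the cyclobutane with its temporary cyclopentane (step 3), then ring B by fragmentation (step 5).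

Key step: step 3

Remark on the chemistry (reading of the target): the target is taken as the trans-fused hydroazulene with the C8a methyl, the C3 isopropyl and both acyloxy groups (C4, C8) on one face (β) and H-3a and the C3 hydroxyl on the other (α).

Remark on conventions: hydroazulenes carry the azulene numbering of the target (C3 carbinol, C3a ring-fusion CH, C4 benzoate carbon, C6 methyl-bearing alkene carbon, C8 isovalerate carbon, C8a quaternary carbon). In the tricycles, C2, C3 and C6 become C3a, C3 and C8a, and C1, C7 and C9 become C4, C8 and C6. All intermediates from the photoadduct up to the enone of step 9 are racemic; their SMILES show the enantiomer that leads to the target. The methyl-bearing centre C9 (later C6) is an epimer mixture until step 9 removes it.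

**Route**

Step 1
Reactants: 1 2-hydroxy-3-methylcyclopent-2-en-1-one
Product: 2 2-methoxy-3-methylcyclopent-2-en-1-one
Conditions: Me2SO4, K2CO3, acetone, reflux
Reagents that add atoms: dimethyl sulfate COS(=O)(=O)OC
Why: Williamson-type O-alkylation of the enolised 1,2-dione gives the enol methyl ether; no stereocentre is formed.

Step 2
Reactants: 3 dimethyl 3-methylpentanedioate
Product: 4 4-methyl-1,2-bis(trimethylsilyloxy)cyclopent-1-ene
Conditions: Na, Me3SiCl, toluene, reflux
Reagents that add atoms: chlorotrimethylsilane C[Si](C)(C)Cl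
Why: Acyloin condensation with in situ silylation (Rühlmann variant) traps the five-membered enediolate as its bis-silyl ether; the product has a mirror plane through C4, so no stereochemistry arises.

Step 3
Reactants: 2 2-methoxy-3-methylcyclopent-2-en-1-one; 4 4-methyl-1,2-bis(trimethylsilyloxy)cyclopent-1-ene
Product: 5 rac-2-methoxy-6,9-dimethyl-1,7-bis(trimethylsilyloxy)tricyclo[5.3.0.0(2,6)]decan-3-one (cis-anti-cis; C9 epimers)
Conditions: hν (350 nm, Pyrex), 4 (3 equiv), hexane, 0 °C
Reagents that add atoms: none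
Why: Excitation of enone 2 and intersystem crossing give the triplet, which adds to the electron-rich alkene 4 to a triplet 1,4-biradical that closes after spin inversion, so that the C8–C8a and C3a–C4 bonds (C6–C7 and C1–C2 of the tricycle) form in one operation. The closest known reaction type is the enone–alkene [2+2] photocycloaddition of cyclopent-2-enones with 1,2-bis(trimethylsilyloxy)cycloalkenes, the photochemical half of a two-carbon ring expansion of the de Mayo kind. The only ring closed is the cyclobutane, by recombination of the 1,4-biradical, and it must be cis-fused to ring A because a trans-fused bicyclo[3.2.0]heptanone is too strained; this fixes the C6 quaternary centre (later C8a) relative to C2 (later C3a) and puts the methoxy leaving group on the face of the C6 methyl group. The two siloxy carbons are cis to each other by the ring constraint of 4; their orientation relative to ring A and the C9 centre are not controlled and need not be, because steps 5 and 9 erase them. No regioselectivity is needed, since 4 has a mirror plane; the chemoselectivity needed (cycloaddition before secondary photolysis of the α-methoxy ketone product) is secured by irradiating at 350 nm, where only the enone absorbs, with 4 in excess.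

Step 4
Reactants: 5 rac-2-methoxy-6,9-dimethyl-1,7-bis(trimethylsilyloxy)tricyclo[5.3.0.0(2,6)]decan-3-one (cis-anti-cis; C9 epimers)
Product: 6 rac-2-methoxy-6,9-dimethyl-3-(propan-2-yl)-1,7-bis(trimethylsilyloxy)tricyclo[5.3.0.0(2,6)]decan-3-ol (isopropyl cis to 2-OMe; C9 epimers)
Conditions: i-PrMgCl, CeCl3, THF, −78 to 0 °C
Reagents that add atoms: isopropylmagnesium chloride CC(C)[Mg]Cl
Why: 1,2-Addition of the organocerium reagent (low basicity, little β-hydride reduction) should occur on the convex face of the cis-fused bicyclo[3.2.0]heptanone, anti to the cyclobutane, which places the isopropyl group cis to the C6 methyl group and the hydroxyl on the concave face and so sets the future C3.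

Step 5
Reactants: 6 rac-2-methoxy-6,9-dimethyl-3-(propan-2-yl)-1,7-bis(trimethylsilyloxy)tricyclo[5.3.0.0(2,6)]decan-3-ol (isopropyl cis to 2-OMe; C9 epimers)
Product: 8 rac-3α-hydroxy-3aβ-methoxy-6,8aβ-dimethyl-3β-(propan-2-yl)perhydroazulene-4,8-dione (cis-fused; C6 epimers), via cyclobutane triol 7 (not isolated)
Conditions: K2CO3 (cat.), MeOH, 0 °C; evaporation; then Pb(OAc)4, CH2Cl2, 0 °C
Reagents that add atoms: none
Why: Methanolysis of the two tertiary trimethylsilyl ethers and Criegee glycol cleavage of the strained cis-cyclobutane-1,2-diol cut the temporary C1–C7 bond (C4–C8) and open the bicycle to ring B; the C3 hydroxyl has no free vicinal partner because C3a is a methyl ether, and all photoadduct isomers converge because both carbinol carbons become carbonyl groups.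

Step 6
Reactants: 8 rac-3α-hydroxy-3aβ-methoxy-6,8aβ-dimethyl-3β-(propan-2-yl)perhydroazulene-4,8-dione (cis-fused; C6 epimers)
Product: 10 rac-3α-hydroxy-6,8aβ-dimethyl-3β-(propan-2-yl)-3aαH-perhydroazulene-4,8-dione (trans-fused; C6 epimers), via samarium enolate 9 (not isolated)
Conditions: SmI2 (2.5 equiv), THF–MeOH, −78 °C; pH 7 buffer
Reagents that add atoms: none
Why: SmI2 reduction of an α-alkoxy ketone (two single-electron transfers with loss of methoxide) gives the C3a=C4 enolate regiospecifically, and its kinetic protonation by methanol should occur on the α face because the β face of C3a is flanked by the C8a methyl and the C3 isopropyl groups, which sets the trans ring fusion without equilibration.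

Step 7
Reactants: 10 rac-3α-hydroxy-6,8aβ-dimethyl-3β-(propan-2-yl)-3aαH-perhydroazulene-4,8-dione (trans-fused; C6 epimers)
Product: 11 rac-3α,4β-dihydroxy-6,8aβ-dimethyl-3β-(propan-2-yl)-3aαH-perhydroazulen-8-one (C6 epimers)
Conditions: Me4NBH(OAc)3, MeCN–AcOH, −30 °C
Reagents that add atoms: none
Why: Evans–Saksena reduction: the α-oriented C3 hydroxyl exchanges onto boron and delivers hydride through a six-membered transition state to the α face of the C4 carbonyl, giving the 4β alcohol (anti-1,3-diol), while the C8 ketone, which has no β-hydroxyl, is not reduced by this reagent.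

Step 8
Reactants: 11 rac-3α,4β-dihydroxy-6,8aβ-dimethyl-3β-(propan-2-yl)-3aαH-perhydroazulen-8-one (C6 epimers); 12 4-(tert-butyldimethylsilyloxy)benzoic acid
Product: 14 rac-3α-hydroxy-6,8aβ-dimethyl-8-oxo-3β-(propan-2-yl)-3aαH-perhydroazulen-4β-yl 4-(tert-butyldimethylsilyloxy)benzoate (C6 epimers), via mixed anhydride 13 (not isolated)
Conditions: 2,4,6-trichlorobenzoyl chloride, Et3N, THF, rt; then 4-(dimethylamino)pyridine, toluene, 50 °C
Reagents that add atoms: none
Why: Yamaguchi esterification through the mixed anhydride acylates only the secondary C4 hydroxyl, since the tertiary C3 hydroxyl is inert and the acyl-transfer catalyst attacks the unhindered aroyl carbonyl; no stereocentre is touched.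

Step 9
Reactants: 14 rac-3α-hydroxy-6,8aβ-dimethyl-8-oxo-3β-(propan-2-yl)-3aαH-perhydroazulen-4β-yl 4-(tert-butyldimethylsilyloxy)benzoate (C6 epimers)
Product: 16 rac-6,8aβ-dimethyl-8-oxo-3β-(propan-2-yl)-3α-(trimethylsilyloxy)-1,2,3,3aα,4,5,8,8a-octahydroazulen-4β-yl 4-(tert-butyldimethylsilyloxy)benzoate, via silyl enol ether 15 (not isolated)
Conditions: Me3SiOTf, Et3N, CH2Cl2, 0 °C; then Pd(OAc)2 (1.1 equiv), MeCN, rt
Reagents that add atoms: trimethylsilyl trifluoromethanesulfonate C[Si](C)(C)OS(=O)(=O)C(F)(F)F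
Why: Soft enolisation can only go towards C7 because C8a is quaternary (the C3 hydroxyl is silylated at the same time), and Saegusa–Ito oxidation of the silyl enol ether (oxa-π-allylpalladium, β-hydride elimination of H-6) gives the C6=C7 enone, which removes the C6 stereocentre so that both epimers converge.

Step 10
Reactants: 16 rac-6,8aβ-dimethyl-8-oxo-3β-(propan-2-yl)-3α-(trimethylsilyloxy)-1,2,3,3aα,4,5,8,8a-octahydroazulen-4β-yl 4-(tert-butyldimethylsilyloxy)benzoate
Product: 17 (3S,3aS,4R,8S,8aS)-8-hydroxy-6,8a-dimethyl-3-(propan-2-yl)-3-(trimethylsilyloxy)-1,2,3,3a,4,5,8,8a-octahydroazulen-4-yl 4-(tert-butyldimethylsilyloxy)benzoate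
Conditions: (R)-1-methyl-3,3-diphenyltetrahydro-1H,3H-pyrrolo[1,2-c][1,3,2]oxazaborole (0.5 equiv), catecholborane (0.6 equiv), toluene, −78 °C
Reagents that add atoms: none
Why: Corey–Bakshi–Shibata reduction used as a kinetic resolution: for the enantiomer of 16 that leads to the target, catalyst-controlled 1,2-hydride delivery (quaternary C8a as the large group) coincides with the substrate-preferred attack on the α face anti to the C8a methyl group and gives the 8β (8S) alcohol, whereas the mirror-image enone is mismatched and should be recovered as ketone by chromatography.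

Step 11
Reactants: 17 (3S,3aS,4R,8S,8aS)-8-hydroxy-6,8a-dimethyl-3-(propan-2-yl)-3-(trimethylsilyloxy)-1,2,3,3a,4,5,8,8a-octahydroazulen-4-yl 4-(tert-butyldimethylsilyloxy)benzoate
Product: 18 (3S,3aS,4R,8S,8aS)-6,8a-dimethyl-8-(3-methylbutanoyloxy)-3-(propan-2-yl)-3-(trimethylsilyloxy)-1,2,3,3a,4,5,8,8a-octahydroazulen-4-yl 4-(tert-butyldimethylsilyloxy)benzoate
Conditions: 3-methylbutanoyl chloride, pyridine, 4-(dimethylamino)pyridine (cat.), CH2Cl2, 0 °C to rt
Reagents that add atoms: 3-methylbutanoyl chloride CC(C)CC(Cl)=O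
Why: Acylation of the secondary allylic C8 hydroxyl by the acid chloride under nucleophilic catalysis; the tertiary C3 oxygen is silylated and no stereocentre is affected.

Step 12
Reactants: 18 (3S,3aS,4R,8S,8aS)-6,8a-dimethyl-8-(3-methylbutanoyloxy)-3-(propan-2-yl)-3-(trimethylsilyloxy)-1,2,3,3a,4,5,8,8a-octahydroazulen-4-yl 4-(tert-butyldimethylsilyloxy)benzoate
Product: 19 (3S,3aS,4R,8S,8aS)-3-hydroxy-6,8a-dimethyl-8-(3-methylbutanoyloxy)-3-(propan-2-yl)-1,2,3,3a,4,5,8,8a-octahydroazulen-4-yl 4-hydroxybenzoate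
Conditions: Bu4NF, AcOH, THF, 0 °C
Reagents that add atoms: none
Why: Fluoride-mediated desilylation cleaves the phenolic tert-butyldimethylsilyl ether and the tertiary trimethylsilyl ether, and buffering with acetic acid should keep the aryl ester and the allylic ester intact; no stereocentre is affected.

**Compound list**

1 | 2-hydroxy-3-methylcyclopent-2-en-1-one | CC1=C(O)C(=O)CC1 | starting material
2 | 2-methoxy-3-methylcyclopent-2-en-1-one | COC1=C(C)CCC1=O | intermediate
3 | dimethyl 3-methylpentanedioate | COC(=O)CC(C)CC(=O)OC | starting material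
4 | 4-methyl-1,2-bis(trimethylsilyloxy)cyclopent-1-ene | CC1CC(O[Si](C)(C)C)=C(O[Si](C)(C)C)C1 | intermediate
5 | rac-2-methoxy-6,9-dimethyl-1,7-bis(trimethylsilyloxy)tricyclo[5.3.0.0(2,6)]decan-3-one (cis-anti-cis; C9 epimers) | CC1C[C@]3(O[Si](C)(C)C)[C@@]2(C)CCC(=O)[C@@]2(OC)[C@]3(O[Si](C)(C)C)C1 | intermediate
6 | rac-2-methoxy-6,9-dimethyl-3-(propan-2-yl)-1,7-bis(trimethylsilyloxy)tricyclo[5.3.0.0(2,6)]decan-3-ol (isopropyl cis to 2-OMe; C9 epimers) | CC1C[C@]3(O[Si](C)(C)C)[C@@]2(C)CC[C@](O)(C(C)C)[C@@]2(OC)[C@]3(O[Si](C)(C)C)C1 | intermediate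
7 | cyclobutane triol: rac-2-methoxy-6,9-dimethyl-3-(propan-2-yl)tricyclo[5.3.0.0(2,6)]decane-1,3,7-triol | CC1C[C@]3(O)[C@@]2(C)CC[C@](O)(C(C)C)[C@@]2(OC)[C@]3(O)C1 | intermediate
8 | rac-3α-hydroxy-3aβ-methoxy-6,8aβ-dimethyl-3β-(propan-2-yl)perhydroazulene-4,8-dione (cis-fused; C6 epimers) | CC1CC(=O)[C@@]2(C)CC[C@](O)(C(C)C)[C@@]2(OC)C(=O)C1 | intermediate
9 | samarium enolate: C3a=C4 diiodosamarium enolate of 10 | CC1CC(=O)[C@@]2(C)CC[C@](O)(C(C)C)C2=C(O[Sm](I)I)C1 | intermediate
10 | rac-3α-hydroxy-6,8aβ-dimethyl-3β-(propan-2-yl)-3aαH-perhydroazulene-4,8-dione (trans-fused; C6 epimers) | CC1CC(=O)[C@@]2(C)CC[C@](O)(C(C)C)[C@@H]2C(=O)C1 | intermediate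
11 | rac-3α,4β-dihydroxy-6,8aβ-dimethyl-3β-(propan-2-yl)-3aαH-perhydroazulen-8-one (C6 epimers) | CC1CC(=O)[C@@]2(C)CC[C@](O)(C(C)C)[C@@H]2[C@H](O)C1 | intermediate
12 | 4-(tert-butyldimethylsilyloxy)benzoic acid | CC(C)(C)[Si](C)(C)Oc1ccc(cc1)C(O)=O | starting material
13 | mixed anhydride: 4-(tert-butyldimethylsilyloxy)benzoic 2,4,6-trichlorobenzoic anhydride | CC(C)(C)[Si](C)(C)Oc1ccc(cc1)C(=O)OC(=O)c1c(Cl)cc(Cl)cc1Cl | intermediate
14 | rac-3α-hydroxy-6,8aβ-dimethyl-8-oxo-3β-(propan-2-yl)-3aαH-perhydroazulen-4β-yl 4-(tert-butyldimethylsilyloxy)benzoate (C6 epimers) | CC1CC(=O)[C@@]2(C)CC[C@](O)(C(C)C)[C@@H]2[C@H](OC(=O)c3ccc(O[Si](C)(C)C(C)(C)C)cc3)C1 | intermediate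
15 | silyl enol ether: rac-6,8aβ-dimethyl-3β-(propan-2-yl)-3α,8-bis(trimethylsilyloxy)-1,2,3,3aα,4,5,6,8a-octahydroazulen-4β-yl 4-(tert-butyldimethylsilyloxy)benzoate (C6 epimers) | CC1C=C(O[Si](C)(C)C)[C@@]2(C)CC[C@](O[Si](C)(C)C)(C(C)C)[C@@H]2[C@H](OC(=O)c3ccc(O[Si](C)(C)C(C)(C)C)cc3)C1 | intermediate
16 | rac-6,8aβ-dimethyl-8-oxo-3β-(propan-2-yl)-3α-(trimethylsilyloxy)-1,2,3,3aα,4,5,8,8a-octahydroazulen-4β-yl 4-(tert-butyldimethylsilyloxy)benzoate | CC1=CC(=O)[C@@]2(C)CC[C@](O[Si](C)(C)C)(C(C)C)[C@@H]2[C@H](OC(=O)c3ccc(O[Si](C)(C)C(C)(C)C)cc3)C1 | intermediate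
17 | (3S,3aS,4R,8S,8aS)-8-hydroxy-6,8a-dimethyl-3-(propan-2-yl)-3-(trimethylsilyloxy)-1,2,3,3a,4,5,8,8a-octahydroazulen-4-yl 4-(tert-butyldimethylsilyloxy)benzoate | CC1=C[C@H](O)[C@@]2(C)CC[C@](O[Si](C)(C)C)(C(C)C)[C@@H]2[C@H](OC(=O)c3ccc(O[Si](C)(C)C(C)(C)C)cc3)C1 | intermediate
18 | (3S,3aS,4R,8S,8aS)-6,8a-dimethyl-8-(3-methylbutanoyloxy)-3-(propan-2-yl)-3-(trimethylsilyloxy)-1,2,3,3a,4,5,8,8a-octahydroazulen-4-yl 4-(tert-butyldimethylsilyloxy)benzoate | CC1=C[C@H](OC(=O)CC(C)C)[C@@]2(C)CC[C@](O[Si](C)(C)C)(C(C)C)[C@@H]2[C@H](OC(=O)c3ccc(O[Si](C)(C)C(C)(C)C)cc3)C1 | intermediate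
19 | (3S,3aS,4R,8S,8aS)-3-hydroxy-6,8a-dimethyl-8-(3-methylbutanoyloxy)-3-(propan-2-yl)-1,2,3,3a,4,5,8,8a-octahydroazulen-4-yl 4-hydroxybenzoate | CC1=C[C@H](OC(=O)CC(C)C)[C@@]2(C)CC[C@](O)(C(C)C)[C@@H]2[C@H](OC(=O)c2ccc(O)cc2)C1 | target

**Step count**

Total step count: 12. Longest linear sequence: 11 steps (1 to 19 through steps 1 and 3 to 12, or 3 to 19 through steps 2 to 12).

**Steps most likely to fail, with fallbacks**

Step 3. The cycloaddition joins two fully substituted double bonds, so ring closure may be too slow and the excited enone may instead be consumed by hydrogen abstraction from the methoxy group or by decomposition of the silyl enol ether. The fallback gives up the C3a methoxy group and with it the kinetic control of C3a. It sets out from 4 and commercial 3-methylcyclopent-2-en-1-one: irradiation as in step 3 should give the photoadduct rac-6,9-dimethyl-1,7-bis(trimethylsilyloxy)tricyclo[5.3.0.0(2,6)]decan-3-one F1, a substrate type with direct precedent. Addition of i-PrMgCl/CeCl3 gives the carbinol rac-6,9-dimethyl-3-(propan-2-yl)-1,7-bis(trimethylsilyloxy)tricyclo[5.3.0.0(2,6)]decan-3-ol F2, K2CO3 in MeOH gives the triol rac-6,9-dimethyl-3-(propan-2-yl)tricyclo[5.3.0.0(2,6)]decane-1,3,7-triol F3, and Pb(OAc)4 gives the cis-fused hydroxy-dione rac-3α-hydroxy-6,8aβ-dimethyl-3β-(propan-2-yl)-3aβH-perhydroazulene-4,8-dione F4. C3a is then inverted under thermodynamic control (1,8-diazabicyclo[5.4.0]undec-7-ene, toluene, rt); the equilibrium may well favour the cis isomer, so the trans isomer is separated and the cis isomer re-equilibrated. The route is rejoined at 10.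

Step 6. Protonation of the enolate may not be selective for the α face, or the kinetic product may equilibrate during work-up, which would give the cis ring fusion. The fallback sets C3a by a syn hydroboration instead of a protonation. It sets out from 8: the samarium enolate 9 is generated without a proton source and trapped with N-phenylbis(trifluoromethanesulfonimide) as the enol triflate rac-3α-hydroxy-6,8aβ-dimethyl-8-oxo-3β-(propan-2-yl)-1,2,3,5,6,7,8,8a-octahydroazulen-4-yl trifluoromethanesulfonate F5. Reduction with Pd(OAc)2, PPh3, HCO2H and Bu3N gives the C3a=C4 alkene rac-3α-hydroxy-6,8aβ-dimethyl-3β-(propan-2-yl)-1,2,3,5,6,7-hexahydroazulen-8(8aH)-one F6. BH3·THF then NaOH/H2O2 should add H and OH syn on the α face, away from the C8a methyl and C3 isopropyl groups, and also reduces the C8 ketone, giving the triol rac-6,8aβ-dimethyl-3β-(propan-2-yl)-3aαH-perhydroazulene-3α,4α,8-triol F7. Dess–Martin periodinane oxidises both secondary alcohols, and the route is rejoined at 10.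

Step 10. The reduction may not discriminate well enough between the two enantiomers of 16, because background reduction and the mismatched pathway both feed the wrong enantiomer of the alcohol and lower the enantiomeric purity. The fallback separates the enantiomers as covalent diastereomers. It sets out from 16: Luche reduction (NaBH4, CeCl3·7H2O, MeOH, −78 °C) under substrate control gives 17 together with its enantiomer ent-17 F8. Reaction with (S)-1-(naphthalen-1-yl)ethyl isocyanate (4-(dimethylamino)pyridine, toluene, 80 °C) gives the carbamate of 17 F9 and the carbamate of ent-17 F10, which are separated on silica. Cleavage of F9 with HSiCl3 and Et3N returns the alcohol, and the route is rejoined at 17.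

**Further compounds**

F1 | step 3 | rac-6,9-dimethyl-1,7-bis(trimethylsilyloxy)tricyclo[5.3.0.0(2,6)]decan-3-one | CC1C[C@]3(O[Si](C)(C)C)[C@@]2(C)CCC(=O)[C@H]2[C@]3(O[Si](C)(C)C)C1
F2 | step 3 | rac-6,9-dimethyl-3-(propan-2-yl)-1,7-bis(trimethylsilyloxy)tricyclo[5.3.0.0(2,6)]decan-3-ol | CC1C[C@]3(O[Si](C)(C)C)[C@@]2(C)CC[C@](O)(C(C)C)[C@H]2[C@]3(O[Si](C)(C)C)C1
F3 | step 3 | rac-6,9-dimethyl-3-(propan-2-yl)tricyclo[5.3.0.0(2,6)]decane-1,3,7-triol | CC1C[C@]3(O)[C@@]2(C)CC[C@](O)(C(C)C)[C@H]2[C@]3(O)C1
F4 | step 3 | rac-3α-hydroxy-6,8aβ-dimethyl-3β-(propan-2-yl)-3aβH-perhydroazulene-4,8-dione | CC1CC(=O)[C@@]2(C)CC[C@](O)(C(C)C)[C@H]2C(=O)C1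
F5 | step 6 | rac-3α-hydroxy-6,8aβ-dimethyl-8-oxo-3β-(propan-2-yl)-1,2,3,5,6,7,8,8a-octahydroazulen-4-yl trifluoromethanesulfonate | CC1CC(=O)[C@@]2(C)CC[C@](O)(C(C)C)C2=C(OS(=O)(=O)C(F)(F)F)C1
F6 | step 6 | rac-3α-hydroxy-6,8aβ-dimethyl-3β-(propan-2-yl)-1,2,3,5,6,7-hexahydroazulen-8(8aH)-one | CC1CC(=O)[C@@]2(C)CC[C@](O)(C(C)C)C2=CC1
F7 | step 6 | rac-6,8aβ-dimethyl-3β-(propan-2-yl)-3aαH-perhydroazulene-3α,4α,8-triol | CC1CC(O)[C@@]2(C)CC[C@](O)(C(C)C)[C@@H]2[C@@H](O)C1
F8 | step 10 | ent-17 ((3R,3aR,4S,8R,8aR) enantiomer of 17) | CC1=C[C@@H](O)[C@]2(C)CC[C@@](O[Si](C)(C)C)(C(C)C)[C@H]2[C@@H](OC(=O)c3ccc(O[Si](C)(C)C(C)(C)C)cc3)C1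
F9 | step 10 | carbamate of 17 with (S)-1-(naphthalen-1-yl)ethyl isocyanate | CC1=C[C@H](OC(=O)N[C@@H](C)c3cccc4ccccc34)[C@@]2(C)CC[C@](O[Si](C)(C)C)(C(C)C)[C@@H]2[C@H](OC(=O)c3ccc(O[Si](C)(C)C(C)(C)C)cc3)C1
F10 | step 10 | carbamate of ent-17 with (S)-1-(naphthalen-1-yl)ethyl isocyanate | CC1=C[C@@H](OC(=O)N[C@@H](C)c3cccc4ccccc34)[C@]2(C)CC[C@@](O[Si](C)(C)C)(C(C)C)[C@H]2[C@@H](OC(=O)c3ccc(O[Si](C)(C)C(C)(C)C)cc3)C1
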